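**Assumption:** the target has no stereocentre and its only alkene carries two identical methyl groups, so it is achiral; "single enantiomer" is read as the one compound drawn, and no stereocontrol is needed.

## Retrosynthetic overview

1. Both benzene rings are bought intact; no ring is formed in the route.
2. Ring A: methyl 2,6-dihydroxy-4-methylbenzoate 1 + prenol 2 ⇒ mono-C-prenylated resorcylate 3 (C–C bond ortho to OH; the two open positions of 1 are equivalent).
3. Ring B: 3,5-dimethoxybenzyl alcohol 4 ⇒ 2-iodo derivative 5 (iodine at the carbon that will carry the ether oxygen).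
4. Key disconnection: the diaryl ether C–O bond of target 6, between the less hindered phenol oxygen of 3 and C2 of 5. It is made last, with the free CH2OH of 5 as an internal directing group, so no protecting groups or redox adjustments are needed.

## Route

Step 1
Reactants: 1 methyl 2,6-dihydroxy-4-methylbenzoate; 2 3-methylbut-2-en-1-ol (prenol)
Product: 3 methyl 2,6-dihydroxy-4-methyl-3-(3-methylbut-2-en-1-yl)benzoate
Conditions: acidic Al2O3 (Brockmann I), 2 (1.1 equiv), ClCH2CH2Cl, 80 °C
Reagents that add atoms: none
Why: Alumina-templated Friedel–Crafts ortho-allylation: phenol and allylic alcohol co-adsorb and the incipient prenyl cation is delivered to the carbon ortho to a surface-bound OH; C3 and C5 of symmetric 1 are equivalent (each ortho to one OH, para to the other), so only mono- versus bis-alkylation needs control (stop at about 80% conversion, recycle 1), the mild surface acidity limits chroman formation, and water is the only by-product.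

Step 2
Reactants: 4 (3,5-dimethoxyphenyl)methanol
Product: 5 (2-iodo-3,5-dimethoxyphenyl)methanol
Conditions: NIS (1.05 equiv), MeCN, 0 °C to rt, dark
Reagents that add atoms: N-iodosuccinimide, O=C1CCC(=O)N1I
Why: Electrophilic aromatic iodination (SEAr) occurs at C2, which is para to one OMe and ortho to the other, in preference to C4 between the two OMe groups, as in the well-known bromination of 4; the neutral, cold conditions leave the benzylic alcohol untouched.

Step 3
Reactants: 3 methyl 2,6-dihydroxy-4-methyl-3-(3-methylbut-2-en-1-yl)benzoate; 5 (2-iodo-3,5-dimethoxyphenyl)methanol (1.3 equiv)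
Product: 6 methyl 2-hydroxy-6-[2-(hydroxymethyl)-4,6-dimethoxyphenoxy]-4-methyl-3-(3-methylbut-2-en-1-yl)benzoate
Conditions: CuI (10 mol %), Cs2CO3 (2.5 equiv), 4 Å MS, 1,4-dioxane, 80 °C, Ar
Reagents that add atoms: none
Why: Proposed new method: hydroxymethyl-directed (substrate-as-ligand) Ullmann diaryl ether coupling, in which the benzylic alkoxide of 5 (formed reversibly on copper under carbonate, as in Cu-catalysed arylation of aliphatic alcohols) and the phenoxide of 3 both bind Cu(I) to give an electron-rich cuprate that holds the C–I bond next to the metal, so oxidative addition is intramolecular and gives a five-membered oxa-cupra(III)cycle; the tethered alkoxide cannot reductively eliminate with the aryl carbon (that would give a benzoxete), so the only productive reductive elimination is aryl–OAr, which forms the diaryl ether and releases the CH2OH unchanged; this template effect should offset the electron-rich, 2,6-disubstituted nature of 5, and the crowded aryl–Cu(III) centre should select the phenoxide of 3 flanked by H (6-OH) over the one flanked by the prenyl group (2-OH), the latter staying hydrogen-bonded to the ester; the closest known reaction types are the ortho-carboxylate-accelerated (Hurtley/Ullmann–Goldberg) couplings of 2-halobenzoic acids and ligand-accelerated Cu-catalysed Ullmann diaryl ether synthesis, neither of which, to my knowledge, has been shown with a free ortho-CH2OH as the internal anionic ligand on a tetrasubstituted, electron-rich aryl iodide; no stereocentre is formed, and the ester, prenyl alkene and remaining hindered phenol are inert to Cu(I)/carbonate under argon.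

## Compound list

1 | methyl 2,6-dihydroxy-4-methylbenzoate | COC(=O)c1c(O)cc(C)cc1O | starting material
2 | 3-methylbut-2-en-1-ol (prenol) | CC(C)=CCO | starting material
3 | methyl 2,6-dihydroxy-4-methyl-3-(3-methylbut-2-en-1-yl)benzoate | COC(=O)c1c(O)cc(C)c(CC=C(C)C)c1O | intermediate
4 | (3,5-dimethoxyphenyl)methanol | COc1cc(CO)cc(OC)c1 | starting material
5 | (2-iodo-3,5-dimethoxyphenyl)methanol | COc1cc(CO)c(I)c(OC)c1 | intermediate
6 | methyl 2-hydroxy-6-[2-(hydroxymethyl)-4,6-dimethoxyphenoxy]-4-methyl-3-(3-methylbut-2-en-1-yl)benzoate | COC(=O)c1c(Oc2c(CO)cc(OC)cc2OC)cc(C)c(CC=C(C)C)c1O | target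

## Summary and risks

Total step count: 3. Longest linear sequence: 2 steps (1 → 3 → 6; the branch 4 → 5 → 6 is equally long).

Steps most likely to fail, most risky first:

**Step 3 (the proposed new coupling).** Risks are slow oxidative addition if the alkoxide does not engage copper, proto-deiodination of 5, and self-etherification of 5. The fallback uses known chemistry and sets out from 3. Compound 3 is coupled with commercial 2-bromo-3,5-dimethoxybenzaldehyde (COc1cc(C=O)c(Br)c(OC)c1) under standard ligand-accelerated Ullmann conditions for hindered diaryl ethers (CuI 10 mol %, picolinic acid 20 mol %, K3PO4, DMSO, 90 °C). The ortho-formyl group activates the C–Br bond, and the product is methyl 6-(2-formyl-4,6-dimethoxyphenoxy)-2-hydroxy-4-methyl-3-(3-methylbut-2-en-1-yl)benzoate F1. Reduction of the aldehyde with NaBH4 in MeOH/THF at 0 °C, which leaves the hindered salicylate ester and the alkene alone, comes back to the route at 6.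

**Step 1 (C-prenylation).** Risks are bis-prenylation, chroman formation by cyclisation of the prenyl group onto the neighbouring OH, and low reactivity of the hydrogen-bonded resorcylate. The fallback replaces direct C-alkylation with O-alkylation followed by a sigmatropic shift and sets out from 1. Mono-O-alkylation of 1 with 3-chloro-3-methylbut-1-yne (CC(C)(Cl)C#C; K2CO3, KI, cat. CuI, acetone, 60 °C) gives methyl 2-hydroxy-4-methyl-6-[(2-methylbut-3-yn-2-yl)oxy]benzoate F2. Semi-hydrogenation (H2, Lindlar catalyst, quinoline, EtOAc) gives methyl 2-hydroxy-4-methyl-6-[(2-methylbut-3-en-2-yl)oxy]benzoate F3. Heating in toluene at 110 °C effects an aromatic Claisen rearrangement to the only free ortho carbon. This passes through methyl 2-hydroxy-4-methyl-5-(3-methylbut-2-en-1-yl)-6-oxocyclohexa-1,3-diene-1-carboxylate F4 (racemic dienone, not isolated), which tautomerises and so comes back to the route at 3.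

**Step 2 (iodination).** Risks are some 4-iodo or di-iodo product and oxidation of the benzylic alcohol by the I(+) reagent. The fallback installs the halogen in two stages and sets out from 4. Bromination with NBS (MeCN, 0 °C), whose C2 selectivity on this substrate is well established, gives (2-bromo-3,5-dimethoxyphenyl)methanol F5. A copper-catalysed aromatic Finkelstein exchange (CuI 5 mol %, trans-N,N'-dimethylcyclohexane-1,2-diamine 10 mol %, NaI, dioxane, 110 °C) then comes back to the route at 5.

## Further compounds

F1 | step 3 | methyl 6-(2-formyl-4,6-dimethoxyphenoxy)-2-hydroxy-4-methyl-3-(3-methylbut-2-en-1-yl)benzoate | COC(=O)c1c(Oc2c(C=O)cc(OC)cc2OC)cc(C)c(CC=C(C)C)c1O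
F2 | step 1 | methyl 2-hydroxy-4-methyl-6-[(2-methylbut-3-yn-2-yl)oxy]benzoate | COC(=O)c1c(O)cc(C)cc1OC(C)(C)C#C
F3 | step 1 | methyl 2-hydroxy-4-methyl-6-[(2-methylbut-3-en-2-yl)oxy]benzoate | COC(=O)c1c(O)cc(C)cc1OC(C)(C)C=C
F4 | step 1 | methyl 2-hydroxy-4-methyl-5-(3-methylbut-2-en-1-yl)-6-oxocyclohexa-1,3-diene-1-carboxylate (racemic, not isolated) | COC(=O)C1=C(O)C=C(C)C(CC=C(C)C)C1=O
F5 | step 2 | (2-bromo-3,5-dimethoxyphenyl)methanol | COc1cc(CO)c(Br)c(OC)c1
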